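**Assumptions (one line):** atom numbers and α/β follow ent‑kaurane numbering of the target; (R)‑but‑3‑en‑2‑ol is bought as the single enantiomer and is the only source of chirality. The route is a paper design and has not been run.

## Retrosynthetic overview

1. Target ⇐ 15‑deoxo‑16‑ene (late C15 allylic oxidation) ⇐ ring D by 5‑exo vinyl‑radical closure (C16–C13) onto a Δ12 allylic alcohol.
2. Lactone ring B and ring C are formed together by an intramolecular Diels–Alder reaction: a 2‑silyloxydiene on C10 adds to a C20–O‑tethered 2‑(2‑bromoallyl)acrylate; the C11 silyl enol ether then gives enone, then 11‑OH.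
3. The IMDA precursor comes from a ring‑A neopentyl alcohol carrying the 6,19‑methyl acetal, itself made from a bridged C19–O–C20 lactone / C5 ketone (formaldehyde aldol, Wittig, acid methanolysis).
4. The C10 quaternary centre is set by Claisen rearrangement of the allyl enol ether made from methyl 2‑oxocyclohexanecarboxylate and (R)‑but‑3‑en‑2‑ol (1,3‑chirality transfer).
5. Ring order: A (bought) → tetrahydrofuran acetal → B + C (IMDA) → D (radical).

## Route

**Step 1**
Reactants: 1 methyl 2‑oxocyclohexane‑1‑carboxylate; 2 (R)‑but‑3‑en‑2‑ol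
Product: 3 methyl 2‑{[(2S)‑but‑3‑en‑2‑yl]oxy}cyclohex‑1‑ene‑1‑carboxylate
Conditions: PPh3, DIAD, toluene, 0 °C→rt
Reagents that add atoms: none (only 2)
Why: Mitsunobu O‑alkylation of the H‑bonded enol of the β‑keto ester, with SN2 inversion at the carbinol carbon, gives the (S)‑allyl enol ether.

**Step 2**
Reactants: 3
Product: 4 methyl (1R)‑1‑[(2E)‑but‑2‑en‑1‑yl]‑2‑oxocyclohexane‑1‑carboxylate
Conditions: toluene, BHT, 130 °C, sealed tube
Reagents that add atoms: none
Why: Claisen [3,3] rearrangement through a chair transition state with the carbinol methyl equatorial; the ring‑locked enol ether geometry makes the chirality transfer unambiguous, giving (R) at C10 and the E‑alkene.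

**Step 3**
Reactants: 4
Product: 5 methyl (1R)‑1‑[(2E)‑but‑2‑en‑1‑yl]‑3‑methyl‑2‑oxocyclohexane‑1‑carboxylate (C3 epimers, irrelevant)
Conditions: LDA, THF, –78 °C; MeI
Reagents that add atoms: iodomethane, CI
Why: enolate alkylation at the only enolisable α‑position (future C4); the new centre is re‑enolised in the next step.

**Step 4**
Reactants: 5
Product: 6 (1R,5S)‑1‑[(2E)‑but‑2‑en‑1‑yl]‑5‑methyl‑3‑oxabicyclo[3.3.1]nonane‑2,9‑dione
Conditions: LDA, THF, –78→–20 °C; CH2O (g, from paraformaldehyde), –78 °C→rt; AcOH quench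
Reagents that add atoms: formaldehyde, C=O
Why: aldol with formaldehyde; only the aldolate cis to the CO2Me can lactonise (1,3‑diaxial δ‑lactone, loss of MeOH) while the trans aldolate reverts by retro‑aldol, so the C4 quaternary centre is dictated by C10.

**Step 5**
Reactants: 6
Product: 7 (1R,5R)‑1‑[(2E)‑but‑2‑en‑1‑yl]‑9‑(methoxymethylidene)‑5‑methyl‑3‑oxabicyclo[3.3.1]nonan‑2‑one (bridgeheads unchanged)
Conditions: Ph3P(Cl)CH2OMe, KHMDS, THF, 0→50 °C
Reagents that add atoms: (methoxymethyl)triphenylphosphonium chloride, COC[P+](c1ccccc1)(c1ccccc1)c1ccccc1.[Cl-]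
Why: Wittig methoxymethylenation of the non‑enolisable bridging ketone, whose flanking substituents are tied back in the bicycle; this introduces C6.

**Step 6**
Reactants: 7
Product: 8 methyl 7‑[(2E)‑but‑2‑en‑1‑yl]‑1‑methoxy‑3a‑methyl‑octahydro‑2‑benzofuran‑7‑carboxylate. Cis‑fused; CO2Me (C20), C19H2–O and C6 on one face; 4‑Me, H‑5, 6‑OMe and the butenyl on the other.
Conditions: AcCl (HCl in situ), MeOH, 0→50 °C
Reagents that add atoms: methanol, CO
Why: acid methanolysis opens the strained lactone to the C20 methyl ester, and the freed C19–OH traps the C6 oxocarbenium from the enol ether as the cis‑fused five‑membered acetal; C5 equilibrates through the enol ether and the exo‑OMe anomer is the thermodynamic one.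

**Step 7**
Reactants: 8
Product: 9 the corresponding C20 primary alcohol (7‑hydroxymethyl compound)
Conditions: LiAlH4, THF, 0 °C
Reagents that add atoms: none (hydride only)
Why: ester reduction; acetal and alkene are inert.

**Step 8**
Reactants: 9
Product: 10 spiro‑lactol (C20–O–C11H(OH)–C9H2 ring on C10; anomer mixture)
Conditions: O3, CH2Cl2/MeOH, –78 °C; Me2S
Reagents that add atoms: ozone, [O-][O+]=O
Why: ozonolysis of the only alkene (acetaldehyde lost); the γ‑hydroxy aldehyde closes to the lactol.

**Step 9**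
Reactants: 10
Product: 11 diol: C20H2OH and C9H2–C11H(OH)–CH=CH2 on C10 (C11 epimers)
Conditions: vinylmagnesium bromide (3.5 equiv), THF, 0 °C→rt
Reagents that add atoms: vinylmagnesium bromide, C=C[Mg]Br
Why: Grignard addition to the ring‑opened lactol aldehyde supplies C12 and C13.

**Step 10**
Reactants: 11
Product: 12 1‑[7‑(hydroxymethyl)‑1‑methoxy‑3a‑methyl‑octahydro‑2‑benzofuran‑7‑yl]but‑3‑en‑2‑one (vinyl ketone, free C20–OH)
Conditions: activated MnO2, CH2Cl2, rt
Reagents that add atoms: none
Why: MnO2 oxidises only the allylic secondary alcohol; the neopentyl primary alcohol is untouched.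

**Step 11**
Reactants: 13 diethyl malonate; 14 2,3‑dibromopropene
Product: 15 diethyl 2‑(2‑bromoprop‑2‑en‑1‑yl)malonate
Conditions: NaH, THF, 0 °C→rt (malonate in excess)
Reagents that add atoms: none (both are reactants)
Why: malonate SN2 alkylation at the allylic bromide; the vinyl bromide is inert.

**Step 12**
Reactants: 15
Product: 16 2‑(2‑bromoprop‑2‑en‑1‑yl)malonic acid
Conditions: KOH, EtOH/H2O, rt; then HCl
Reagents that add atoms: water (as hydroxide), O
Why: saponification.

**Step 13**
Reactants: 16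
Product: 17 4‑bromo‑2‑methylidenepent‑4‑enoic acid [2‑(2‑bromoallyl)acrylic acid]
Conditions: (CH2O)n, Et2NH, EtOAc, reflux
Reagents that add atoms: formaldehyde, C=O
Why: Mannich condensation with decarboxylative elimination gives the α‑substituted acrylic acid.

**Step 14**
Reactants: 12; 17
Product: 18 the C20–O ester of 12 with 17
Conditions: 17, (COCl)2, cat. DMF, CH2Cl2; then 12, pyridine, 0 °C
Reagents that add atoms: none (only 17)
Why: acylation of the primary alcohol through the acid chloride; no DMAP, to spare the vinyl ketone.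

**Step 15**
Reactants: 18
Product: 19 (Z)‑2‑(tert‑butyldimethylsilyloxy)‑1,3‑diene: C10–C9H=C11(OTBS)–C12H=C13H2
Conditions: TBSOTf, Et3N, CH2Cl2, –78 °C
Reagents that add atoms: TBSOTf, CC(C)(C)[Si](C)(C)OS(=O)(=O)C(F)(F)F
Why: soft enolisation toward C9, the only enolisable position; the Z enol ether keeps the bulky C10 trans to the vinyl group, which is the geometry the cycloaddition needs.

**Step 16**
Reactants: 19
Product: 20 tricyclic δ‑lactone with C11(OTBS)=C12 silyl enol ether. C8 is quaternary (C7 lactone carbonyl and 2‑bromoallyl), with H‑9 cis to the bromoallyl group and C11 anti to C5 about C9–C10.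
Conditions: toluene (0.01 M), BHT, 170 °C, sealed tube
Reagents that add atoms: none
Why: type‑1 intramolecular Diels–Alder forming rings B and C (bonds C8–C9 and C13–C14). The tether carbonyl sits endo, giving the cis lactone/cyclohexene fusion at C8; A(1,3) strain with the C11–OTBS places the small C1H2 inside and C5 away from the diene, which sets C9.

**Step 17**
Reactants: 20
Product: 21 enone: C11=O, C12=C13
Conditions: PhSeCl, CH2Cl2, –78 °C; then H2O2, pyridine, 0 °C→rt
Reagents that add atoms: none (selenium is lost)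
Why: selenenylation of the silyl enol ether at C12 and selenoxide syn‑elimination, which can only go toward C13; C9 is never enolised.

**Step 18**
Reactants: 21
Product: 22 allylic alcohol: 11‑OH cis to C10 and trans to H‑9, C12=C13
Conditions: NaBH4, CeCl3·7H2O, MeOH, –78 °C
Reagents that add atoms: none (hydride only)
Why: Luche 1,2‑reduction; hydride is predicted to add to the face opposite the C10 quaternary carbon and lactone bridge, setting C11.

**Step 19**
Reactants: 22
Product: 23 15‑deoxo‑Angustifolin (bicyclo[3.2.1]octane with 16‑exo‑methylene, C15H2, 11‑OH)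
Conditions: Bu3SnH, AIBN, benzene, 80 °C (Bu3SnH not too dilute)
Reagents that add atoms: none (H only)
Why: the vinyl radical from the bromide closes 5‑exo‑trig onto C13; the bridge can only form on the face bearing the C8 side chain, which sets C13.

**Step 20**
Reactants: 23
Product: 24 15‑hydroxy compound (C15 epimer irrelevant)
Conditions: SeO2 (0.5 equiv), t‑BuOOH, CH2Cl2, rt
Reagents that add atoms: selenium dioxide / tert‑butyl hydroperoxide, O=[Se]=O / CC(C)(C)OO
Why: ene/[2,3] allylic hydroxylation at C15; the only other allylic position is the bridgehead C13, which cannot react (Bredt).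

**Step 21**
Reactants: 24
Product: 25 Angustifolin
Conditions: activated MnO2, CH2Cl2, rt
Reagents that add atoms: none
Why: selective oxidation of the allylic C15–OH to the enone; the saturated 11‑OH is not oxidised.

## Compound list

1 | methyl 2‑oxocyclohexane‑1‑carboxylate | O=C1CCCCC1C(=O)OC | starting material
2 | (R)‑but‑3‑en‑2‑ol | C[C@@H](O)C=C | starting material
3 | methyl 2‑{[(2S)‑but‑3‑en‑2‑yl]oxy}cyclohex‑1‑ene‑1‑carboxylate | C=C[C@H](C)OC1=C(C(=O)OC)CCCC1 | intermediate
4 | methyl (1R)‑1‑[(2E)‑but‑2‑enyl]‑2‑oxocyclohexane‑1‑carboxylate | C/C=C/C[C@@]1(CCCCC1=O)C(=O)OC | intermediate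
5 | methyl (1R)‑1‑[(2E)‑but‑2‑enyl]‑3‑methyl‑2‑oxocyclohexane‑1‑carboxylate | C/C=C/C[C@@]1(CCCC(C)C1=O)C(=O)OC | intermediate
6 | (1R,5S)‑1‑[(2E)‑but‑2‑enyl]‑5‑methyl‑3‑oxabicyclo[3.3.1]nonane‑2,9‑dione | C/C=C/C[C@@]12C(=O)[C@@](C)(CCC1)COC2=O | intermediate
7 | 9‑(methoxymethylidene) analogue of 6 | C/C=C/C[C@@]12C(=COC)[C@@](C)(CCC1)COC2=O | intermediate
8 | methyl 7‑[(2E)‑but‑2‑enyl]‑1‑methoxy‑3a‑methyl‑octahydro‑2‑benzofuran‑7‑carboxylate | C/C=C/C[C@@]1(CCC[C@@]2(C)CO[C@H](OC)[C@H]21)C(=O)OC | intermediate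
9 | C20 alcohol from 8 | C/C=C/C[C@@]1(CCC[C@@]2(C)CO[C@H](OC)[C@H]21)CO | intermediate
10 | spiro‑lactol | OC1C[C@@]2(CCC[C@@]3(C)CO[C@H](OC)[C@H]32)CO1 | intermediate
11 | vinyl carbinol diol | C=CC(O)C[C@@]1(CCC[C@@]2(C)CO[C@H](OC)[C@H]21)CO | intermediate
12 | hydroxy vinyl ketone | C=CC(=O)C[C@@]1(CCC[C@@]2(C)CO[C@H](OC)[C@H]21)CO | intermediate
13 | diethyl malonate | CCOC(=O)CC(=O)OCC | starting material
14 | 2,3‑dibromopropene | C=C(Br)CBr | starting material
15 | diethyl 2‑(2‑bromoprop‑2‑enyl)malonate | CCOC(=O)C(CC(Br)=C)C(=O)OCC | intermediate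
16 | 2‑(2‑bromoprop‑2‑enyl)malonic acid | OC(=O)C(CC(Br)=C)C(=O)O | intermediate
17 | 4‑bromo‑2‑methylidenepent‑4‑enoic acid | C=C(Br)CC(=C)C(=O)O | intermediate
18 | acrylate ester of 12 | C=CC(=O)C[C@@]1(CCC[C@@]2(C)CO[C@H](OC)[C@H]21)COC(=O)C(=C)CC(Br)=C | intermediate
19 | (Z)‑2‑silyloxydiene ester | C=C/C(O[Si](C)(C)C(C)(C)C)=C/[C@@]1(CCC[C@@]2(C)CO[C@H](OC)[C@H]21)COC(=O)C(=C)CC(Br)=C | intermediate
20 | IMDA adduct (silyl enol ether) | C=C(Br)C[C@]12CCC=C(O[Si](C)(C)C(C)(C)C)[C@H]1[C@@]1(CCC[C@@]3(C)CO[C@H](OC)[C@H]31)COC2=O | intermediate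
21 | Δ12‑11‑enone | C=C(Br)C[C@]12CC=CC(=O)[C@H]1[C@@]1(CCC[C@@]3(C)CO[C@H](OC)[C@H]31)COC2=O | intermediate
22 | 11‑hydroxy‑Δ12 allylic alcohol | C=C(Br)C[C@]12CC=C[C@@H](O)[C@H]1[C@@]1(CCC[C@@]3(C)CO[C@H](OC)[C@H]31)COC2=O | intermediate
23 | 15‑deoxo‑Angustifolin | C=C1C[C@]23C[C@H]1C[C@@H](O)[C@H]2[C@@]1(CCC[C@@]2(C)CO[C@H](OC)[C@H]21)COC3=O | intermediate
24 | 15‑hydroxy‑15‑deoxo‑Angustifolin | C=C1C(O)[C@]23C[C@H]1C[C@@H](O)[C@H]2[C@@]1(CCC[C@@]2(C)CO[C@H](OC)[C@H]21)COC3=O | intermediate
25 | Angustifolin | C=C1C(=O)[C@]23C[C@H]1C[C@@H](O)[C@H]2[C@@]1(CCC[C@@]2(C)CO[C@H](OC)[C@H]21)COC3=O | target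

## Summary

**Total steps:** 21.
**Longest linear sequence:** 18 (steps 1–10 and 14–21, from compound 1).

**Three steps most likely to fail, with fallbacks:**

1. **Step 16 (IMDA).** The ester tether is slow to reach the reactive conformer, a quaternary C8 is formed, and the 2‑silyloxy group is electronically mismatched for the enforced regiochemistry. Fallback: esterify 12 with plain acryloyl chloride so that no quaternary centre forms in the cycloaddition, then introduce the 2‑bromoallyl group afterwards by alkylating the lactone enolate (LDA, 2,3‑dibromopropene) on the face syn to H‑9.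
2. **Step 1 (Mitsunobu O‑alkylation).** C‑alkylation or SN2′ would erode the chirality transfer. Fallback: transesterify 1 with (S)‑but‑3‑en‑2‑ol to the allyl β‑keto ester and run a dianionic ester‑enolate Carroll rearrangement (LDA, 2.2 equiv, THF, –78→65 °C; MeI trap); the chelated enolate gives the same (R)‑4.
3. **Step 5 (Wittig on the congested bridging ketone).** Fallback: Corey–Chaykovsky epoxidation (Me2S=CH2) followed by Lewis‑acid Meinwald rearrangement to the C6 aldehyde, which is then taken through the same acid methanolysis to 8.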